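## Retrosynthetic overview

- The target comes from acetylation at O8 and lactol oxidation of the product of a CrCl2/NiCl2 ring closure (C6–C7) of an acyclic bis-epoxy iodo-dialdehyde. That closure forms the ten-membered carbocycle and the five-membered oxygen ring (as a lactol) in one step, last.
- Both oxiranes are made before the large ring, by one reagent-controlled dioxirane epoxidation of the acyclic (4E,1(10)Z)-diene.
- Key union (C8–C9): allylboration of a C5 iodo-enal (C7, C8, C11–C13) with an α-chiral C10 allylic boronate (C1–C6, C9, C10, C14, C15). The two pieces have 12 non-hydrogen atoms each without protecting groups; the step sets C8 and the Z olefin.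
- Boronate: pent-4-yn-1-ol, carboalumination (E olefin, C15), then lithiation–borylation with isopropenyl-B(pin). Enal: dihydroxyacetone via a butenolide template that fixes the tetrasubstituted olefin geometry and is then opened.
- Ring order: template butenolide (opened) → two oxiranes → ten-membered ring with dihydrofuranol → butenolide.

Assumption: locants C1–C15 are the germacrane locants of the target (C12 lactone carbonyl, C13 acetoxymethyl carbon, C14/C15 the methyls on C10/C4); the target is (1R,4R,5R,6S,8S,10S). (+)-Sparteine and the D-fructose-derived Shi ketone are bought.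

## Route

Step 1
Reactants: 1 1,3-dihydroxyacetone
Product: 3 4-(hydroxymethyl)furan-2(5H)-one, via hydroxy ester 2 (not isolated)
Conditions: Ph3P=CHCO2Et (1.1 equiv), CH2Cl2, rt, 16 h
Reagents that add atoms: ethyl (triphenylphosphoranylidene)acetate (CCOC(=O)C=P(c1ccccc1)(c1ccccc1)c1ccccc1)
Why: Wittig olefination of the ketone is followed by spontaneous lactonisation of the CH2OH group cis to the ester, and since the two CH2OH groups are identical no olefin isomers arise while the ring now marks the CH2–O carbon (future C13) that is cis to the future C8.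

Step 2
Reactants: 3 4-(hydroxymethyl)furan-2(5H)-one
Product: 4 4-{[(tert-butyldimethylsilyl)oxy]methyl}furan-2(5H)-one
Conditions: TBSCl, imidazole, DMF, 0 °C to rt
Reagents that add atoms: tert-butyldimethylsilyl chloride (CC(C)(C)[Si](C)(C)Cl)
Why: Standard silyl ether formation on the primary alcohol protects O12 through the organometallic and oxidation steps.

Step 3
Reactants: 4 4-{[(tert-butyldimethylsilyl)oxy]methyl}furan-2(5H)-one
Product: 5 4-{[(tert-butyldimethylsilyl)oxy]methyl}-3-iodofuran-2(5H)-one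
Conditions: I2 (2 equiv), pyridine, CH2Cl2, rt, dark
Reagents that add atoms: iodine (II)
Why: Johnson-type α-iodination of the conjugated lactone, in which pyridine adds reversibly at the β-carbon, the enolate is iodinated at C7 and pyridinium iodide is eliminated.

Step 4
Reactants: 5 4-{[(tert-butyldimethylsilyl)oxy]methyl}-3-iodofuran-2(5H)-one
Product: 7 (Z)-4-acetoxy-2-iodo-N-methoxy-N-methyl-3-{[(tert-butyldimethylsilyl)oxy]methyl}but-2-enamide, via hydroxy amide 6 (not isolated)
Conditions: AlMe3, MeNHOMe·HCl, CH2Cl2, 0 °C to rt; then Ac2O, pyridine, 4-(dimethylamino)pyridine (cat.), 0 °C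
Reagents that add atoms: N,O-dimethylhydroxylamine hydrochloride (CNOC.Cl); acetic anhydride (CC(=O)OC(C)=O)
Why: Weinreb aminolysis of the lactone with the aluminium amide opens the ring with the olefin geometry retained (C13–O cis to the amide, iodine cis to C12), and the alkoxide is acetylated in the same flask before it can relactonise.

Step 5
Reactants: 7 (Z)-acetoxy iodo Weinreb amide
Product: 8 (Z)-4-acetoxy-2-iodo-3-{[(tert-butyldimethylsilyl)oxy]methyl}but-2-enal
Conditions: Cp2Zr(H)Cl (1.5 equiv), THF, rt, 15 min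
Reagents that add atoms: none
Why: Chemoselective reduction of the Weinreb amide to the aldehyde by hydrozirconation of the amide carbonyl with Cp2Zr(H)Cl, which leaves the acetate, silyl ether and vinyl iodide untouched.

Step 6
Reactants: 9 pent-4-yn-1-ol
Product: 10 pent-4-yn-1-yl N,N-diisopropylcarbamate
Conditions: iPr2NC(O)Cl, Et3N, CH2Cl2, reflux
Reagents that add atoms: N,N-diisopropylcarbamoyl chloride (CC(C)N(C(C)C)C(=O)Cl)
Why: O-Carbamoylation installs the directing and leaving group needed later for the asymmetric α-lithiation at C1.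

Step 7
Reactants: 10 pent-4-yn-1-yl N,N-diisopropylcarbamate
Product: 12 methyl (E)-6-[(diisopropylcarbamoyl)oxy]-3-methylhex-2-enoate, via alkenylalane 11 (not isolated)
Conditions: AlMe3 (2.5 equiv), Cp2ZrCl2 (25 mol%), CH2Cl2, 0 °C to rt; then ClCO2Me, 0 °C to rt
Reagents that add atoms: trimethylaluminium (C[Al](C)C); methyl chloroformate (COC(=O)Cl)
Why: Negishi zirconium-catalysed carboalumination adds methyl and aluminium syn across the alkyne (methyl to the internal carbon), and acylation of the alkenylalane with retention fixes the E trisubstituted C4=C5 olefin.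

Step 8
Reactants: 12 methyl (E)-6-[(diisopropylcarbamoyl)oxy]-3-methylhex-2-enoate
Product: 13 (E)-6-hydroxy-4-methylhex-4-en-1-yl N,N-diisopropylcarbamate
Conditions: iBu2AlH (2.2 equiv), CH2Cl2, −78 °C; aqueous KNaC4H4O6 work-up
Reagents that add atoms: none
Why: 1,2-Reduction of the enoate to the allylic alcohol with an aluminium hydride, the hindered carbamate being inert at −78 °C.

Step 9
Reactants: 13 (E)-6-hydroxy-4-methylhex-4-en-1-yl N,N-diisopropylcarbamate
Product: 14 (E)-6-[(tert-butyldimethylsilyl)oxy]-4-methylhex-4-en-1-yl N,N-diisopropylcarbamate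
Conditions: TBSCl, imidazole, CH2Cl2, 0 °C to rt
Reagents that add atoms: tert-butyldimethylsilyl chloride (CC(C)(C)[Si](C)(C)Cl)
Why: Standard silylation protects O6 against the alkyllithium used next.

Step 10
Reactants: 15 2-bromopropene
Product: 17 4,4,5,5-tetramethyl-2-(prop-1-en-2-yl)-1,3,2-dioxaborolane, via isopropenylmagnesium bromide 16 (not isolated)
Conditions: Mg, THF, rt; then 2-isopropoxy-4,4,5,5-tetramethyl-1,3,2-dioxaborolane, −78 °C to rt; dilute aqueous HCl work-up
Reagents that add atoms: 2-isopropoxy-4,4,5,5-tetramethyl-1,3,2-dioxaborolane (CC(C)OB1OC(C)(C)C(C)(C)O1)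
Why: Grignard formation and borylation with an alkoxy pinacol borate give the alkenyl boronic ester that supplies C9, C10 and C14.

Step 11
Reactants: 14 (E)-6-[(tert-butyldimethylsilyl)oxy]-4-methylhex-4-en-1-yl N,N-diisopropylcarbamate; 17 isopropenyl pinacol boronate
Product: 20 (S,E)-tert-butyldimethyl{[3,7-dimethyl-6-(4,4,5,5-tetramethyl-1,3,2-dioxaborolan-2-yl)octa-2,7-dien-1-yl]oxy}silane, via lithiated carbamate 18 (not isolated), via borate complex 19 (not isolated)
Conditions: s-BuLi, (+)-sparteine, Et2O, −78 °C, 5 h; then 17, −78 °C, 1 h; then MgBr2·OEt2, Et2O, reflux, 12 h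
Reagents that add atoms: none
Why: Hoppe–Aggarwal lithiation–borylation, in which sparteine-controlled removal of one enantiotopic α-proton gives the configurationally stable (R)-lithiated carbamate, borylation proceeds with retention and the isopropenyl group migrates from boron to carbon with inversion as the carbamate leaves, so the boron-bearing carbon (C1) is set as S.

Step 12
Reactants: 20 (S)-allylic pinacol boronate; 8 (Z)-iodo enal
Product: 22 (2Z,4S,6Z,10E)-12-[(tert-butyldimethylsilyl)oxy]-2-{[(tert-butyldimethylsilyl)oxy]methyl}-4-hydroxy-3-iodo-6,10-dimethyldodeca-2,6,10-trien-1-yl acetate, via O-boryl adduct 21 (not isolated)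
Conditions: toluene (1 M), 40 °C, 48 h; then aqueous NaHCO3, MeOH
Reagents that add atoms: none
Why: Thermal allylboration through a closed six-membered chair transition state with the aldehyde substituent equatorial and the α-alkyl group of the boronate axial (clear of the pinacol methyls and the 2-methyl group), so the S boron-bearing centre is transferred to C8 as S while the new trisubstituted C1=C10 olefin forms with C2 cis to C9.

Step 13
Reactants: 22 (8S)-homoallylic alcohol (1(10)Z,4E-diene)
Product: 23 (1R,4R,5R,8S,10S)-1,10:4,5-bis-epoxide of 22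
Conditions: 1,2:4,5-di-O-isopropylidene-β-D-erythro-2,3-hexodiulo-2,6-pyranose (Shi ketone from D-fructose, 0.6 equiv), KHSO5 (as Oxone, 2KHSO5·KHSO4·K2SO4), K2CO3, Bu4NHSO4 (cat.), Na2B4O7 buffer, MeCN–CH2(OMe)2–H2O, 0 °C, 3 h
Reagents that add atoms: potassium peroxymonosulfate ([K+].[O-]S(=O)(=O)OO)
Why: Shi asymmetric epoxidation, in which the chiral dioxirane attacks each electron-rich trisubstituted olefin through the spiro transition state that puts the lone vinylic hydrogen in the hindered quadrant, giving R at both CH carbons (C1 and C5) and hence by stereospecific syn addition the (1R,10S)-cis and (4R,5R)-trans oxiranes, while the iodinated tetrasubstituted olefin is too hindered and electron-poor to react.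

Step 14
Reactants: 23 bis-epoxide bis-silyl ether
Product: 24 bis-epoxy triol (free O6–H, O8–H and O12–H; C13 acetate)
Conditions: Bu4NF, AcOH (1:1), THF, 0 °C to rt
Reagents that add atoms: none
Why: Fluoride-mediated desilylation of both primary silyl ethers, buffered with acetic acid so that neither acetyl migration nor Payne rearrangement of the 2,3-epoxy alcohol occurs.

Step 15
Reactants: 24 bis-epoxy triol
Product: 25 bis-epoxy iodo-dialdehyde (C6 and C12 aldehydes; free 8S-OH)
Conditions: 2,2,6,6-tetramethylpiperidin-1-oxyl (TEMPO, 20 mol%), PhI(OAc)2 (2.4 equiv), CH2Cl2, rt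
Reagents that add atoms: none
Why: Oxoammonium (TEMPO) oxidation is selective for the two primary alcohols over the hindered secondary C8 alcohol and tolerates the epoxides.

Step 16
Reactants: 25 bis-epoxy iodo-dialdehyde
Product: 27 (1R,4R,5R,6S,8S,10S)-13-acetoxy-1,10:4,5-diepoxy-8,12-dihydroxy-6,12-epoxygermacr-7(11)-ene (lactol; mixture at C12), via hydroxy aldehyde 26 (not isolated)
Conditions: CrCl2 (12 equiv), NiCl2 (2 mol% of the CrCl2), DMSO–THF (3:1), 0.002 M by syringe pump, rt
Reagents that add atoms: none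
Why: Nozaki–Hiyama–Kishi ring closure, in which zerovalent nickel inserts into the vinyl iodide, transmetalation gives the alkenylchromium that adds to the epoxy aldehyde at high dilution to close the ten-membered ring, and the alkoxide then adds to the cis aldehyde as a lactol; the new C6 centre (S) is expected from attack on the aldehyde face left open when the trans-4,5-epoxide lies in the forming ring, by analogy with chromium closures of 4,5-epoxy germacrane aldehydes.

Step 17
Reactants: 27 lactol
Product: 28 (1R,4R,5R,6S,8S,10S)-13-acetoxy-1,10:4,5-diepoxy-8-hydroxygermacr-7(11)-en-12,6-olide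
Conditions: 2,2,6,6-tetramethylpiperidin-1-oxyl (TEMPO, 20 mol%), PhI(OAc)2 (1.1 equiv), CH2Cl2, 0 °C
Reagents that add atoms: none
Why: Oxoammonium oxidation of the lactol to the butenolide is much faster than oxidation of the hindered secondary C8 alcohol.

Step 18
Reactants: 28 8-hydroxy lactone
Product: 29 (1R,4R,5R,6S,8S,10S)-8,13-diacetoxy-1,10:4,5-diepoxygermacr-7(11)-en-12,6-olide (CNP0271844.2)
Conditions: Ac2O, pyridine, 4-(dimethylamino)pyridine (cat.), CH2Cl2, 0 °C to rt
Reagents that add atoms: acetic anhydride (CC(=O)OC(C)=O)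
Why: Nucleophile-catalysed O-acetylation of the remaining secondary alcohol under mild base that does not touch the epoxides or epimerise C6.

## Compound list

1 | 1,3-dihydroxyacetone | OCC(=O)CO | starting material
2 | ethyl 4-hydroxy-3-(hydroxymethyl)but-2-enoate | CCOC(=O)C=C(CO)CO | intermediate
3 | 4-(hydroxymethyl)furan-2(5H)-one | O=C1OCC(CO)=C1 | intermediate
4 | 4-{[(tert-butyldimethylsilyl)oxy]methyl}furan-2(5H)-one | O=C1OCC(CO[Si](C)(C)C(C)(C)C)=C1 | intermediate
5 | 4-{[(tert-butyldimethylsilyl)oxy]methyl}-3-iodofuran-2(5H)-one | O=C1OCC(CO[Si](C)(C)C(C)(C)C)=C1I | intermediate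
6 | (Z)-4-hydroxy-2-iodo-N-methoxy-N-methyl-3-{[(tert-butyldimethylsilyl)oxy]methyl}but-2-enamide (as its aluminium alkoxide) | OC/C(CO[Si](C)(C)C(C)(C)C)=C(/I)C(=O)N(C)OC | intermediate
7 | (Z)-4-acetoxy-2-iodo-N-methoxy-N-methyl-3-{[(tert-butyldimethylsilyl)oxy]methyl}but-2-enamide | CC(=O)OC/C(CO[Si](C)(C)C(C)(C)C)=C(/I)C(=O)N(C)OC | intermediate
8 | (Z)-4-acetoxy-2-iodo-3-{[(tert-butyldimethylsilyl)oxy]methyl}but-2-enal (CHO cis to CH2OAc, I cis to CH2OTBS) | CC(=O)OC/C(CO[Si](C)(C)C(C)(C)C)=C(/I)C=O | intermediate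
9 | pent-4-yn-1-ol | C#CCCCO | starting material
10 | pent-4-yn-1-yl N,N-diisopropylcarbamate | C#CCCCOC(=O)N(C(C)C)C(C)C | intermediate
11 | (E)-{5-[(diisopropylcarbamoyl)oxy]-2-methylpent-1-en-1-yl}dimethylalane | C[Al](C)/C=C(\C)CCCOC(=O)N(C(C)C)C(C)C | intermediate
12 | methyl (E)-6-[(diisopropylcarbamoyl)oxy]-3-methylhex-2-enoate | COC(=O)/C=C(\C)CCCOC(=O)N(C(C)C)C(C)C | intermediate
13 | (E)-6-hydroxy-4-methylhex-4-en-1-yl N,N-diisopropylcarbamate | OC/C=C(\C)CCCOC(=O)N(C(C)C)C(C)C | intermediate
14 | (E)-6-[(tert-butyldimethylsilyl)oxy]-4-methylhex-4-en-1-yl N,N-diisopropylcarbamate | CC(C)(C)[Si](C)(C)OC/C=C(\C)CCCOC(=O)N(C(C)C)C(C)C | intermediate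
15 | 2-bromopropene | CC(Br)=C | starting material
16 | isopropenylmagnesium bromide | CC(=C)[Mg]Br | intermediate
17 | 4,4,5,5-tetramethyl-2-(prop-1-en-2-yl)-1,3,2-dioxaborolane | CC(=C)B1OC(C)(C)C(C)(C)O1 | intermediate
18 | (1R)-1-lithio derivative of 14 (sparteine complex) | CC(C)(C)[Si](C)(C)OC/C=C(\C)CC[C@@H]([Li])OC(=O)N(C(C)C)C(C)C | intermediate
19 | lithium borate complex of 18 with 17 (boron in place of lithium, retention) | CC(C)(C)[Si](C)(C)OC/C=C(\C)CC[C@@H]([B-]1(C(C)=C)OC(C)(C)C(C)(C)O1)OC(=O)N(C(C)C)C(C)C.[Li+] | intermediate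
20 | (S,E)-tert-butyldimethyl{[3,7-dimethyl-6-(4,4,5,5-tetramethyl-1,3,2-dioxaborolan-2-yl)octa-2,7-dien-1-yl]oxy}silane | CC(C)(C)[Si](C)(C)OC/C=C(\C)CC[C@H](B1OC(C)(C)C(C)(C)O1)C(C)=C | intermediate
21 | O-(pinacolboryl) derivative of 22 | CC(=O)OC/C(CO[Si](C)(C)C(C)(C)C)=C(/I)[C@@H](OB1OC(C)(C)C(C)(C)O1)C/C(C)=C\CC/C(C)=C/CO[Si](C)(C)C(C)(C)C | intermediate
22 | (2Z,4S,6Z,10E)-12-[(tert-butyldimethylsilyl)oxy]-2-{[(tert-butyldimethylsilyl)oxy]methyl}-4-hydroxy-3-iodo-6,10-dimethyldodeca-2,6,10-trien-1-yl acetate (8S; 1(10)Z; 4E) | CC(=O)OC/C(CO[Si](C)(C)C(C)(C)C)=C(/I)[C@@H](O)C/C(C)=C\CC/C(C)=C/CO[Si](C)(C)C(C)(C)C | intermediate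
23 | bis-epoxide of 22: (1R,10S)-cis-1,10-epoxide and (4R,5R)-trans-4,5-epoxide, 8S | CC(=O)OC/C(CO[Si](C)(C)C(C)(C)C)=C(/I)[C@@H](O)C[C@]1(C)O[C@@H]1CC[C@@]1(C)O[C@@H]1CO[Si](C)(C)C(C)(C)C | intermediate
24 | bis-epoxy triol (23 without both silyl groups) | CC(=O)OC/C(CO)=C(/I)[C@@H](O)C[C@]1(C)O[C@@H]1CC[C@@]1(C)O[C@@H]1CO | intermediate
25 | bis-epoxy iodo-dialdehyde (C6 and C12 aldehydes, 8S-OH; epoxide geometry as in 23) | CC(=O)OC/C(C=O)=C(/I)[C@@H](O)C[C@]1(C)O[C@@H]1CC[C@@]1(C)O[C@@H]1C=O | intermediate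
26 | ring-closed (6S)-6,8-dihydroxy ten-membered carbocycle with free C12 aldehyde | CC(=O)OC/C(C=O)=C1\[C@@H](O)C[C@]2(C)O[C@@H]2CC[C@@]2(C)O[C@@H]2[C@H]1O | intermediate
27 | (1R,4R,5R,6S,8S,10S)-13-acetoxy-1,10:4,5-diepoxy-8,12-dihydroxy-6,12-epoxygermacr-7(11)-ene (lactol, both C12 epimers) | CC(=O)OCC1=C2[C@@H](O)C[C@]3(C)O[C@@H]3CC[C@@]3(C)O[C@@H]3[C@H]2OC1O | intermediate
28 | (1R,4R,5R,6S,8S,10S)-13-acetoxy-1,10:4,5-diepoxy-8-hydroxygermacr-7(11)-en-12,6-olide | CC(=O)OCC1=C2[C@@H](O)C[C@]3(C)O[C@@H]3CC[C@@]3(C)O[C@@H]3[C@H]2OC1=O | intermediate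
29 | (1R,4R,5R,6S,8S,10S)-8,13-diacetoxy-1,10:4,5-diepoxygermacr-7(11)-en-12,6-olide | CC(=O)OCC1=C2[C@@H](OC(C)=O)C[C@]3(C)O[C@@H]3CC[C@@]3(C)O[C@@H]3[C@H]2OC1=O | target

## Step count

Total: 18 steps. Longest linear sequence: 12 steps (steps 1–5 then 12–18 from dihydroxyacetone; equally steps 6–9 and 11 then 12–18 from pent-4-yn-1-ol).

## Steps most likely to fail, with fallbacks

**Step 12 (allylboration).** The hindered α-substituted pinacol boronate may react slowly or give part of the E olefin, which carries the wrong C8 configuration. The fallback sets out from 14 (with 15 and 8) and returns at 22.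
- 15 is converted to its Grignard reagent and quenched with 9-methoxy-9-borabicyclo[3.3.1]nonane to give 9-isopropenyl-9-borabicyclo[3.3.1]nonane F1.
- Lithiated carbamate 18, made from 14 as in step 11, is borylated with F1 at −78 °C to the lithium borate complex F2.
- F2 rearranges on warming to −40 °C, without Lewis acid, to the (S)-allylborane F3.
- F3 is not isolated; it is re-cooled to −78 °C and treated with aldehyde 8 to give the borinate F4, from which ethanolamine releases 22.
- The borane is far more reactive than the boronate, and its bulky bicyclic boron group forces the α-substituent axial (Z olefin, same chirality transfer).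

**Step 13 (double Shi epoxidation).** The C4=C5 olefin is deactivated by its allylic oxygen and the vinyl iodide may be oxidised on long exposure. The fallback sets out from 22 and returns at 24.
- Both silyl ethers are removed first (Bu4NF/AcOH) to give the diene triol F5.
- Sharpless asymmetric epoxidation (Ti(OiPr)4, D-(−)-diethyl tartrate, t-BuOOH, 4 Å sieves, CH2Cl2, −20 °C) epoxidises only the C4=C5 allylic alcohol, giving the (4R,5R)-epoxy triol F6. The C12 allylic alcohol sits on the inert tetrasubstituted iodo-olefin and the C8 alcohol is only homoallylic.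
- The remaining, more reactive 1(10) olefin alone is then epoxidised with the Shi ketone and KHSO5 (short reaction time) to give 24.

**Step 16 (Ni/Cr ring closure).** The yield of the ten-membered ring and the C6 configuration are the least certain points of the route. The fallback sets out from 24 and returns at 28.
- MnO2 (short contact) oxidises the primary allylic C12 alcohol to the hydroxy enal F7.
- NaClO2/NaH2PO4/2-methylbut-2-ene gives the acid F8, and Me3SiCHN2 its methyl ester F9, a (Z)-β-iodo enoate.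
- TEMPO/PhI(OAc)2 then oxidises the primary C6 alcohol to the epoxy aldehyde F10.
- Ring closure with CrCl2/NiCl2 — if needed with a chiral oxazoline–sulfonamide ligand on chromium to override the substrate preference at C6 — now ends with the chromium alkoxide lactonising onto the cis methyl ester, giving 28 directly without a lactol stage.

## Further compounds

F1 | step 12 | 9-(prop-1-en-2-yl)-9-borabicyclo[3.3.1]nonane | CC(=C)B1C2CCCC1CCC2
F2 | step 12 | lithium borate complex of 18 with F1 | CC(C)(C)[Si](C)(C)OC/C=C(\C)CC[C@@H]([B-]1(C(C)=C)C2CCCC1CCC2)OC(=O)N(C(C)C)C(C)C.[Li+]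
F3 | step 12 | (S,E)-9-{8-[(tert-butyldimethylsilyl)oxy]-2,6-dimethylocta-1,6-dien-3-yl}-9-borabicyclo[3.3.1]nonane | CC(C)(C)[Si](C)(C)OC/C=C(\C)CC[C@H](B1C2CCCC1CCC2)C(C)=C
F4 | step 12 | O-(9-borabicyclo[3.3.1]nonan-9-yl) derivative of 22 | CC(=O)OC/C(CO[Si](C)(C)C(C)(C)C)=C(/I)[C@@H](OB1C2CCCC1CCC2)C/C(C)=C\CC/C(C)=C/CO[Si](C)(C)C(C)(C)C
F5 | step 13 | diene triol (22 without both silyl groups) | CC(=O)OC/C(CO)=C(/I)[C@@H](O)C/C(C)=C\CC/C(C)=C/CO
F6 | step 13 | (4R,5R)-4,5-epoxy triol with intact 1(10)Z olefin | CC(=O)OC/C(CO)=C(/I)[C@@H](O)C/C(C)=C\CC[C@@]1(C)O[C@@H]1CO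
F7 | step 16 | bis-epoxy C12 enal with free O6–H and O8–H | CC(=O)OC/C(C=O)=C(/I)[C@@H](O)C[C@]1(C)O[C@@H]1CC[C@@]1(C)O[C@@H]1CO
F8 | step 16 | corresponding C12 carboxylic acid | CC(=O)OC/C(C(=O)O)=C(/I)[C@@H](O)C[C@]1(C)O[C@@H]1CC[C@@]1(C)O[C@@H]1CO
F9 | step 16 | corresponding C12 methyl ester ((Z)-β-iodo enoate) | CC(=O)OC/C(C(=O)OC)=C(/I)[C@@H](O)C[C@]1(C)O[C@@H]1CC[C@@]1(C)O[C@@H]1CO
F10 | step 16 | C12 methyl ester with C6 aldehyde | CC(=O)OC/C(C(=O)OC)=C(/I)[C@@H](O)C[C@]1(C)O[C@@H]1CC[C@@]1(C)O[C@@H]1C=O
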